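## Analysis of the target

Target 21 is an oxolane (O1, C2, C3, C4, C5) with ring B at C2, methyl groups at C3 and C4, and ring A (4-hydroxyphenyl) at C5. Ring B is a phenol that carries, ortho to its hydroxyl and meta to the oxolane, a 1-arylpropan-2-yl side chain ending in ring C (4-hydroxyphenyl). There are five stereocentres: C2 (R), C3 (S), C4 (R) and C5 (S), whose substituents all lie on one face of the ring, and the side-chain methine (R), which ring B insulates from the oxolane so that the ring cannot control it. The all-cis oxolane is the most crowded diastereomer and must be made under kinetic control and kept from equilibrating. Both ring C–O bonds are benzylic ethers next to para-oxygenated aryl rings, so acid can ionise them and forcing hydrogenolysis can cleave them; the three phenols must stay masked to the end. The side-chain centre is a tertiary benzylic carbon with no functional group nearby, and the two ring aryl groups differ, so ring A and ring B must be placed without ambiguity. The plan rests on the O1–C2 bond: C2 and C3 are traced back to the two carbons of an alkyne bearing ring B, attached to a preformed syn pair C4 (methyl) / C5 (hydroxyl, ring A). The C5 oxygen closes the ring onto the alkyne, and one syn addition of hydrogen to the resulting cyclic enol ether then creates C2 and C3 together.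

## Retrosynthetic reasoning

**21 ⇒ 20.** The hydrogens at C2 and C3 are removed and the three phenols are put back as benzyl ethers, giving the 4,5-dihydrofuran 20. No skeletal bond is cut. The gain is that two stereocentres arise from one suprafacial addition to the face opposite the cis C4 methyl and C5 aryl groups, which is the simplest way to the contra-thermodynamic all-cis array, and deprotection costs no extra step. The forward reaction must saturate a hindered C2=C3 bond and cleave three aryl benzyl ethers while sparing the benzylic ring C–O bonds.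

**20 ⇒ 19.** The C3–CH3 bond is cut to the vinyl iodide 19. Iodine at C3 is exactly what the ring closure leaves behind, and a cross-coupling at an sp2 carbon raises no stereochemical question. The forward reaction must methylate a β-iodo enol ether under neutral, non-aqueous conditions.

**19 ⇒ 18.** The O1–C2 bond and the C3–I bond are cut together, opening the ring to the homopropargylic alcohol 18. This is the place to cut because C2 is the alkyne carbon best able to carry positive charge (it bears ring B) and because the five-membered closure leaves C4 and C5 untouched. The forward reaction must add oxygen and iodine anti across the alkyne with oxygen at C2.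

**18 ⇒ 17 ⇒ 16 + 8.** After re-silylation of the C5 oxygen (17), the bond between the alkyne carbon and ring B is cut. This splits the molecule into two pieces of similar size: alkyne 16 (C3, C4, C5, ring A) and aryl bromide 8 (ring B, side chain, ring C). An sp–sp2 coupling tolerates everything present and involves no stereocentre, so the route becomes convergent.

**16 ⇒ 15 ⇒ 14 ⇒ 13 ⇒ 12.** The terminal alkyne carbon (future C2) is removed by a one-carbon homologation of aldehyde 15. The aldehyde goes back through alcohol 14 and silyl ether 13 to the aldol adduct 12. These are functional-group changes that must preserve the centre next to the carbonyl.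

**12 ⇒ 9 + 10.** The C4–C5 bond is cut by an aldol disconnection to aldehyde 9 and the chiral N-propanoyl oxazolidinone 10. The syn relationship of methyl and hydroxyl in 12 equals the cis relationship of C4 methyl and C5 aryl in the ring. The auxiliary fixes the absolute configuration of both centres in one step.

**8 ⇒ 7.** The two C–H bonds of the side chain are removed, giving the (E)-trisubstituted alkene 7. With no directing group available, the centre is best set by enantioselective hydrogenation of an unfunctionalised alkene. This demands a single alkene geometry, because E and Z isomers would give opposite enantiomers.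

**7 ⇒ 2 + 6; 6 ⇒ 5 ⇒ 3 + 4; 2 ⇒ 1.** The ring B–alkenyl bond is cut to the iodo bromide 2 and the alkenylboronate 6; the C–I bond of 2 reacts first and the bromide is kept for the later union with 16. The geometry of 6 comes from a syn borylcupration of alkyne 5, itself made from iodide 3 and propyne 4. Compound 2 is the benzyl ether of phenol 1.

## Alternatives that were turned down

**Alternative 1:** The ring is taken back to the α-methylene lactone A1 by cutting C4–C5 and the O1–C2 acyl bond. In the forward step a chiral phosphoric acid activates the ester-bearing crotylboronate A2, which transfers its crotyl unit to aldehyde 9 through a chair transition state; the resulting alkoxide lactonises to give A1 with C4 and C5 cis.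
- For: one catalytic step delivers ring A, C4, C5 and a carbonyl at C2 ready to receive ring B, with no auxiliary. On step count to this stage it is clearly stronger than the chosen route, which needs five steps after the aldol to reach 16.
- Against: C3 would come from hydrogenating the exocyclic alkene next to the lactone carbonyl, where the needed cis,cis isomer is the less stable epimer at an enolisable centre. C2 would come from adding an aryl-metal derived from 8 to the lactone and deoxygenating the lactol through a C2 oxocarbenium ion under Lewis acid. Its configuration then depends on the approach of a hydride to a planar cation, and the same acid can ionise the C5–O1 bond next to electron-rich ring A. A2 is also a deactivated allylating agent and 9 an electron-rich aldehyde.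
- Comparison: the chosen route gives up the short front end for a fully predictable syn-aldol and for setting C2 and C3 in one kinetically controlled syn addition with no cation at C2.

**Alternative 2:** The side chain is cut at the ring B–CH bond and at the CH2–ring C bond. The aryllithium A4 (the finished oxolane core) adds to the isopropenylboronic ester A5. Under Pd(OAc)2 with MandyPhos the triflate A6 then triggers aryl migration from boron to carbon and reductive elimination, giving the tertiary boronic ester A3; a stereoretentive protodeboronation would follow.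
- For: it is more convergent than the chosen route, builds the side chain and its centre in one catalytic step, has no alkene-geometry problem, and allows ring C to be varied late.
- Against: the most valuable intermediate, with all four ring centres, is exposed to an organolithium and to the least certain step. The migrating aryl group has an ortho benzyloxy substituent, and α-substituted alkenylboronates giving tertiary boronates are the narrow end of this reaction's scope. Imperfect catalyst control would give diastereomers that differ only at a remote centre and are hard to separate, and the extra protodeboronation can leak configuration.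
- Comparison: the chosen route sets the side-chain centre first, on the small fragment 8. There the minor isomer is an enantiomer that can be assayed and removed, and failure is cheap.

**Alternative 3:** The CH–CH2 bond of the side chain is cut after tying the phenol oxygen of ring B to the CH2 carbon. The diazo ester A8 gives a rhodium carbenoid with Rh2(S-PTTL)4, which inserts into the benzylic ether C–H next to ring C and closes the cis-dihydrobenzofuran A7.
- For: the insertion is intramolecular, forms a five-membered ring at an activated C–H bond, and uses the phenol as its own tether. Its enantiocontrol is probably more predictable than the hydrogenation of a hindered alkene chosen here.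
- Against: A7 has the wrong oxidation level at two positions. The ester must become a methyl group in three operations next to an epimerisable centre, and the C2–O bond must be cleaved reductively. Hydrogenolysis at that point would also remove the aryl bromide and the benzyl ether; postponed to the end, it would have to distinguish this C–O bond from the two benzylic C–O bonds of the oxolane.
- Comparison: the chosen route reaches 8 at the correct oxidation level in five steps with no protecting-group exchange and keeps the only hydrogenolysis for the last step.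

Key step: step 13

Remark on the chemistry: the locants O1, C2 to C5 of the oxolane are kept for the dihydrofuran intermediates. The sense of induction in step 5 is assigned by analogy with simple (E)-1,2-diarylpropenes under the same catalyst class; the mirror-image ligand would be used if the analogy failed.

## Route

Step 1
Reactants: 1 4-bromo-2-iodophenol
Product: 2 1-(benzyloxy)-4-bromo-2-iodobenzene
Conditions: BnBr, K2CO3, DMF, rt
Reagents that add atoms: benzyl bromide, BrCc1ccccc1
Why: Williamson etherification of the phenoxide; benzyl is used on all three phenols because it survives every later step and leaves in the final hydrogenation.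

Step 2
Reactants: 3 1-(benzyloxy)-4-iodobenzene; 4 propyne
Product: 5 1-(benzyloxy)-4-(prop-1-yn-1-yl)benzene
Conditions: Pd(PPh3)2Cl2 (2 mol%), CuI (4 mol%), Et3N, THF, rt, closed vessel
Reagents that add atoms: none
Why: Sonogashira coupling; the aryl iodide reacts at room temperature, so the volatile alkyne 4 can be used as a solution in a closed vessel.

Step 3
Reactants: 5 1-(benzyloxy)-4-(prop-1-yn-1-yl)benzene
Product: 6 2-{(Z)-1-[4-(benzyloxy)phenyl]prop-1-en-2-yl}-4,4,5,5-tetramethyl-1,3,2-dioxaborolane
Conditions: B2pin2, CuCl (5 mol%), Xantphos (5 mol%), NaOt-Bu (10 mol%), MeOH (2 equiv), THF, rt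
Reagents that add atoms: bis(pinacolato)diboron, CC1(C)OB(OC1(C)C)B1OC(C)(C)C(C)(C)O1
Why: Copper-catalysed borylcupration–protonation (formal hydroboration): Cu–Bpin adds syn with copper on the aryl-bearing carbon (benzylic C–Cu stabilisation) and boron on the methyl-bearing carbon, and methanol protonates C–Cu with retention, so a single alkenylboronate with aryl and methyl cis should result.

Step 4
Reactants: 2 1-(benzyloxy)-4-bromo-2-iodobenzene; 6 2-{(Z)-1-[4-(benzyloxy)phenyl]prop-1-en-2-yl}-4,4,5,5-tetramethyl-1,3,2-dioxaborolane
Product: 7 1-(benzyloxy)-2-{(E)-1-[4-(benzyloxy)phenyl]prop-1-en-2-yl}-4-bromobenzene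
Conditions: Pd(dppf)Cl2 (3 mol%), aq. K3PO4, 1,4-dioxane, 60 °C
Reagents that add atoms: none
Why: Suzuki–Miyaura coupling with retention of alkene geometry; oxidative addition into C–I is much faster than into C–Br, so the bromide para to the benzyloxy group is kept for step 11 and the two aryl groups end up trans.

Step 5
Reactants: 7 1-(benzyloxy)-2-{(E)-1-[4-(benzyloxy)phenyl]prop-1-en-2-yl}-4-bromobenzene
Product: 8 1-(benzyloxy)-2-[(2R)-1-[4-(benzyloxy)phenyl]propan-2-yl]-4-bromobenzene
Conditions: H2 (50 bar), [Ir(cod)(L)]BArF (2 mol%), CH2Cl2, rt; L = (S)-4-tert-butyl-2-[2-(di-o-tolylphosphanyl)phenyl]-4,5-dihydrooxazole, cod = cycloocta-1,5-diene, BArF = B[3,5-(CF3)2C6H3]4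
Reagents that add atoms: none
Why: Asymmetric hydrogenation of an unfunctionalised trisubstituted alkene with a cationic iridium phosphinooxazoline catalyst; because 7 is a single geometric isomer, the (S)-ligand should deliver both hydrogens to the face that makes the side-chain centre R, and aryl bromide and benzyl ethers are inert to this catalyst.

Step 6
Reactants: 9 4-(benzyloxy)benzaldehyde; 10 (4S)-4-benzyl-3-propanoyl-1,3-oxazolidin-2-one
Product: 12 (4S)-4-benzyl-3-[(2S,3S)-3-[4-(benzyloxy)phenyl]-3-hydroxy-2-methylpropanoyl]-1,3-oxazolidin-2-one, via Z-boron enolate 11 (not isolated)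
Conditions: Bu2BOTf, i-Pr2NEt, CH2Cl2, 0 °C; 9, −78 to 0 °C; then pH 7 buffer, MeOH, H2O2
Reagents that add atoms: none
Why: Evans syn-aldol reaction; the Z-boron enolate 11 reacts with 9 through a chair (Zimmerman–Traxler) transition state with the oxazolidinone carbonyl turned away from the enolate oxygen, so the aldehyde is met on the face opposite the auxiliary benzyl group and the future C4 and C5 centres form syn in the (2S,3S) sense.

Step 7
Reactants: 12 (4S)-4-benzyl-3-[(2S,3S)-3-[4-(benzyloxy)phenyl]-3-hydroxy-2-methylpropanoyl]-1,3-oxazolidin-2-one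
Product: 13 (4S)-4-benzyl-3-[(2S,3S)-3-[4-(benzyloxy)phenyl]-3-[(tert-butyldimethylsilyl)oxy]-2-methylpropanoyl]-1,3-oxazolidin-2-one
Conditions: TBSOTf, 2,6-lutidine, CH2Cl2, 0 °C
Reagents that add atoms: tert-butyldimethylsilyl triflate, CC(C)(C)[Si](C)(C)OS(=O)(=O)C(F)(F)F
Why: Silylation of the secondary benzylic alcohol; the silyl ether prevents retro-aldol cleavage and blocks the oxygen through reduction, oxidation, homologation and coupling.

Step 8
Reactants: 13 (4S)-4-benzyl-3-[(2S,3S)-3-[4-(benzyloxy)phenyl]-3-[(tert-butyldimethylsilyl)oxy]-2-methylpropanoyl]-1,3-oxazolidin-2-one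
Product: 14 (2R,3S)-3-[4-(benzyloxy)phenyl]-3-[(tert-butyldimethylsilyl)oxy]-2-methylpropan-1-ol
Conditions: LiBH4, H2O (1 equiv), Et2O, 0 °C
Reagents that add atoms: none
Why: Reductive cleavage of the N-acyl oxazolidinone; hydride attacks the more electrophilic exocyclic carbonyl and reduces on to the primary alcohol, the auxiliary is recovered, and no stereocentre is touched (the descriptor at C2 changes only through priorities).

Step 9
Reactants: 14 (2R,3S)-3-[4-(benzyloxy)phenyl]-3-[(tert-butyldimethylsilyl)oxy]-2-methylpropan-1-ol
Product: 15 (2S,3S)-3-[4-(benzyloxy)phenyl]-3-[(tert-butyldimethylsilyl)oxy]-2-methylpropanal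
Conditions: Dess–Martin periodinane, NaHCO3, CH2Cl2, 0 °C to rt
Reagents that add atoms: none
Why: Dess–Martin oxidation under bicarbonate buffer, which is neither basic nor acidic enough to epimerise the α-centre; 15 is used at once without chromatography.

Step 10
Reactants: 15 (2S,3S)-3-[4-(benzyloxy)phenyl]-3-[(tert-butyldimethylsilyl)oxy]-2-methylpropanal
Product: 16 tert-butyl{[(1S,2R)-1-[4-(benzyloxy)phenyl]-2-methylbut-3-yn-1-yl]oxy}dimethylsilane
Conditions: dimethyl (1-diazo-2-oxopropyl)phosphonate, K2CO3, MeOH, 0 °C to rt
Reagents that add atoms: dimethyl (1-diazo-2-oxopropyl)phosphonate, COP(=O)(OC)C(=[N+]=[N-])C(C)=O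
Why: Ohira–Bestmann variant of the Seyferth–Gilbert homologation; the diazomethylphosphonate anion adds to the aldehyde, dimethyl phosphate is eliminated, and loss of N2 with a 1,2-hydrogen shift gives the terminal alkyne under conditions mild enough to keep the adjacent methyl centre.

Step 11
Reactants: 8 1-(benzyloxy)-2-[(2R)-1-[4-(benzyloxy)phenyl]propan-2-yl]-4-bromobenzene; 16 tert-butyl{[(1S,2R)-1-[4-(benzyloxy)phenyl]-2-methylbut-3-yn-1-yl]oxy}dimethylsilane
Product: 17 tert-butyl{[(1S,2R)-1-[4-(benzyloxy)phenyl]-4-{4-(benzyloxy)-3-[(2R)-1-[4-(benzyloxy)phenyl]propan-2-yl]phenyl}-2-methylbut-3-yn-1-yl]oxy}dimethylsilane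
Conditions: Pd(PhCN)2Cl2 (3 mol%), [HP(t-Bu)3]BF4 (6 mol%), CuI (2 mol%), i-Pr2NH, 1,4-dioxane, rt to 50 °C
Reagents that add atoms: none
Why: Sonogashira coupling of a terminal alkyne with an electron-rich aryl bromide; the bulky, electron-rich P(t-Bu)3 ligand lets oxidative addition proceed near room temperature, and this convergent step involves no stereocentre.

Step 12
Reactants: 17 tert-butyl{[(1S,2R)-1-[4-(benzyloxy)phenyl]-4-{4-(benzyloxy)-3-[(2R)-1-[4-(benzyloxy)phenyl]propan-2-yl]phenyl}-2-methylbut-3-yn-1-yl]oxy}dimethylsilane
Product: 18 (1S,2R)-1-[4-(benzyloxy)phenyl]-4-{4-(benzyloxy)-3-[(2R)-1-[4-(benzyloxy)phenyl]propan-2-yl]phenyl}-2-methylbut-3-yn-1-ol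
Conditions: Bu4NF, THF, 0 °C to rt
Reagents that add atoms: none
Why: Fluoride cleavage of the silyl ether frees the C5 hydroxyl as the nucleophile for ring closure; the internal alkyne and the benzyl ethers are unaffected.

Step 13
Reactants: 18 (1S,2R)-1-[4-(benzyloxy)phenyl]-4-{4-(benzyloxy)-3-[(2R)-1-[4-(benzyloxy)phenyl]propan-2-yl]phenyl}-2-methylbut-3-yn-1-ol
Product: 19 (4S,5S)-5-[4-(benzyloxy)phenyl]-2-{4-(benzyloxy)-3-[(2R)-1-[4-(benzyloxy)phenyl]propan-2-yl]phenyl}-3-iodo-4-methyl-4,5-dihydrofuran
Conditions: I2 (3 equiv), NaHCO3 (3 equiv), MeCN, 0 °C to rt, dark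
Reagents that add atoms: iodine, II
Why: Iodine activates the alkyne of 18 as an iodonium-type complex polarised towards the carbon attached to ring B, because the para benzyloxy group stabilises positive charge there. The C5 hydroxyl attacks that carbon anti to iodine, forming O1–C2, and NaHCO3 takes up the proton, so iodine ends at C3 and C2=C3 lies in the ring. The closest known reaction type is the iodine-mediated cyclisation of 3-alkyn-1-ols to 3-iodo-4,5-dihydrofurans. The one ring closes in the 5-endo-dig mode, which is accessible for alkynes; attack at C3 would be 4-exo-dig and give a strained oxetane, so ring size and electronics agree. No stereocentre is created: C4 and C5 come unchanged from the syn-aldol and appear as the cis methyl/aryl pair (the descriptor at C4 changes only because iodine raises the priority of C3). The step needs regioselectivity, secured by the aryl alkyne polarisation, and chemoselectivity, secured by using iodine without oxidant or silver salt so that the alkoxyarene rings are not iodinated. The product is an acid-labile β-iodo enol ether; it should be quenched with thiosulfate, filtered through base-washed silica and used directly in step 14.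

Step 14
Reactants: 19 (4S,5S)-5-[4-(benzyloxy)phenyl]-2-{4-(benzyloxy)-3-[(2R)-1-[4-(benzyloxy)phenyl]propan-2-yl]phenyl}-3-iodo-4-methyl-4,5-dihydrofuran
Product: 20 (4R,5S)-5-[4-(benzyloxy)phenyl]-2-{4-(benzyloxy)-3-[(2R)-1-[4-(benzyloxy)phenyl]propan-2-yl]phenyl}-3,4-dimethyl-4,5-dihydrofuran
Conditions: MeZnCl (2 equiv), Pd(PPh3)4 (5 mol%), THF, rt to 45 °C
Reagents that add atoms: methylzinc chloride, C[Zn]Cl
Why: Negishi coupling: oxidative addition of zerovalent palladium into the vinyl C–I bond, transmetalation from zinc and reductive elimination place the C3 methyl under neutral, non-aqueous conditions that the enol ether tolerates.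

Step 15
Reactants: 20 (4R,5S)-5-[4-(benzyloxy)phenyl]-2-{4-(benzyloxy)-3-[(2R)-1-[4-(benzyloxy)phenyl]propan-2-yl]phenyl}-3,4-dimethyl-4,5-dihydrofuran
Product: 21 4-[(2R,3S,4R,5S)-5-(4-hydroxyphenyl)-3,4-dimethyloxolan-2-yl]-2-[(2R)-1-(4-hydroxyphenyl)propan-2-yl]phenol
Conditions: H2 (1–4 bar), 10% Pd/C, EtOAc–EtOH, rt
Reagents that add atoms: none
Why: Heterogeneous hydrogenation; the enol ether binds the catalyst on the face opposite the cis C4 methyl and C5 aryl groups, and syn delivery of both hydrogens to C2 and C3 from that face puts ring B and the C3 methyl on the side of the existing substituents (2R,3S, all-cis), while the three benzyl ethers are hydrogenolysed in the same neutral operation.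

## Compound list

1 | 4-bromo-2-iodophenol | Oc1ccc(Br)cc1I | starting material
2 | 1-(benzyloxy)-4-bromo-2-iodobenzene | Brc1ccc(OCc2ccccc2)c(I)c1 | intermediate
3 | 1-(benzyloxy)-4-iodobenzene | Ic1ccc(OCc2ccccc2)cc1 | starting material
4 | propyne | CC#C | starting material
5 | 1-(benzyloxy)-4-(prop-1-yn-1-yl)benzene | CC#Cc1ccc(OCc2ccccc2)cc1 | intermediate
6 | 2-{(Z)-1-[4-(benzyloxy)phenyl]prop-1-en-2-yl}-4,4,5,5-tetramethyl-1,3,2-dioxaborolane | C/C(B1OC(C)(C)C(C)(C)O1)=C\c1ccc(OCc2ccccc2)cc1 | intermediate
7 | 1-(benzyloxy)-2-{(E)-1-[4-(benzyloxy)phenyl]prop-1-en-2-yl}-4-bromobenzene | C/C(c1cc(Br)ccc1OCc1ccccc1)=C\c1ccc(OCc2ccccc2)cc1 | intermediate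
8 | 1-(benzyloxy)-2-[(2R)-1-[4-(benzyloxy)phenyl]propan-2-yl]-4-bromobenzene | Brc1ccc(OCc2ccccc2)c([C@H](C)Cc2ccc(OCc3ccccc3)cc2)c1 | intermediate
9 | 4-(benzyloxy)benzaldehyde | O=Cc1ccc(OCc2ccccc2)cc1 | starting material
10 | (4S)-4-benzyl-3-propanoyl-1,3-oxazolidin-2-one | CCC(=O)N1[C@@H](Cc2ccccc2)COC1=O | starting material
11 | (4S)-4-benzyl-3-{(1Z)-1-[(dibutylboranyl)oxy]prop-1-en-1-yl}-1,3-oxazolidin-2-one | C/C=C(\OB(CCCC)CCCC)N1[C@@H](Cc2ccccc2)COC1=O | intermediate (not isolated)
12 | (4S)-4-benzyl-3-[(2S,3S)-3-[4-(benzyloxy)phenyl]-3-hydroxy-2-methylpropanoyl]-1,3-oxazolidin-2-one | O=C([C@@H](C)[C@H](O)c1ccc(OCc2ccccc2)cc1)N1[C@@H](Cc2ccccc2)COC1=O | intermediate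
13 | (4S)-4-benzyl-3-[(2S,3S)-3-[4-(benzyloxy)phenyl]-3-[(tert-butyldimethylsilyl)oxy]-2-methylpropanoyl]-1,3-oxazolidin-2-one | O=C([C@@H](C)[C@H](O[Si](C)(C)C(C)(C)C)c1ccc(OCc2ccccc2)cc1)N1[C@@H](Cc2ccccc2)COC1=O | intermediate
14 | (2R,3S)-3-[4-(benzyloxy)phenyl]-3-[(tert-butyldimethylsilyl)oxy]-2-methylpropan-1-ol | OC[C@@H](C)[C@H](O[Si](C)(C)C(C)(C)C)c1ccc(OCc2ccccc2)cc1 | intermediate
15 | (2S,3S)-3-[4-(benzyloxy)phenyl]-3-[(tert-butyldimethylsilyl)oxy]-2-methylpropanal | O=C[C@@H](C)[C@H](O[Si](C)(C)C(C)(C)C)c1ccc(OCc2ccccc2)cc1 | intermediate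
16 | tert-butyl{[(1S,2R)-1-[4-(benzyloxy)phenyl]-2-methylbut-3-yn-1-yl]oxy}dimethylsilane | C#C[C@@H](C)[C@H](O[Si](C)(C)C(C)(C)C)c1ccc(OCc2ccccc2)cc1 | intermediate
17 | tert-butyl{[(1S,2R)-1-[4-(benzyloxy)phenyl]-4-{4-(benzyloxy)-3-[(2R)-1-[4-(benzyloxy)phenyl]propan-2-yl]phenyl}-2-methylbut-3-yn-1-yl]oxy}dimethylsilane | C[C@H](C#Cc1ccc(OCc2ccccc2)c([C@H](C)Cc2ccc(OCc3ccccc3)cc2)c1)[C@H](O[Si](C)(C)C(C)(C)C)c1ccc(OCc2ccccc2)cc1 | intermediate
18 | (1S,2R)-1-[4-(benzyloxy)phenyl]-4-{4-(benzyloxy)-3-[(2R)-1-[4-(benzyloxy)phenyl]propan-2-yl]phenyl}-2-methylbut-3-yn-1-ol | C[C@H](C#Cc1ccc(OCc2ccccc2)c([C@H](C)Cc2ccc(OCc3ccccc3)cc2)c1)[C@H](O)c1ccc(OCc2ccccc2)cc1 | intermediate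
19 | (4S,5S)-5-[4-(benzyloxy)phenyl]-2-{4-(benzyloxy)-3-[(2R)-1-[4-(benzyloxy)phenyl]propan-2-yl]phenyl}-3-iodo-4-methyl-4,5-dihydrofuran | C[C@@H]1C(I)=C(c2ccc(OCc3ccccc3)c([C@H](C)Cc3ccc(OCc4ccccc4)cc3)c2)O[C@@H]1c1ccc(OCc2ccccc2)cc1 | intermediate
20 | (4R,5S)-5-[4-(benzyloxy)phenyl]-2-{4-(benzyloxy)-3-[(2R)-1-[4-(benzyloxy)phenyl]propan-2-yl]phenyl}-3,4-dimethyl-4,5-dihydrofuran | C[C@@H]1C(C)=C(c2ccc(OCc3ccccc3)c([C@H](C)Cc3ccc(OCc4ccccc4)cc3)c2)O[C@@H]1c1ccc(OCc2ccccc2)cc1 | intermediate
21 | 4-[(2R,3S,4R,5S)-5-(4-hydroxyphenyl)-3,4-dimethyloxolan-2-yl]-2-[(2R)-1-(4-hydroxyphenyl)propan-2-yl]phenol | C[C@@H]1[C@H](C)[C@H](c2ccc(O)c([C@H](C)Cc3ccc(O)cc3)c2)O[C@@H]1c1ccc(O)cc1 | target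

## Step count and least certain steps

Total: 15 steps. Longest linear sequence: 10 steps (steps 6 to 15, from 9 and 10); the ring B branch (steps 1 to 5) joins at step 11.

**Step 13 (key step).** The enol ether product is more electron-rich than the alkyne it comes from. The likely failure is further attack of iodine on it, leading to aromatisation to the furan with loss of C4 and C5, together with acid-promoted hydrolysis on work-up. The fallback sets out from 18 and separates ring closure from halogenation. Cationic gold catalysis (AuCl(PPh3) with AgOTf, toluene, rt) should effect the same 5-endo-dig hydroalkoxylation without any oxidant and give (4R,5S)-5-[4-(benzyloxy)phenyl]-2-{4-(benzyloxy)-3-[(2R)-1-[4-(benzyloxy)phenyl]propan-2-yl]phenyl}-4-methyl-4,5-dihydrofuran F1. One equivalent of N-iodosuccinimide with 2,6-lutidine then iodinates the enol ether at C3 with loss of the C3 proton, which comes back to the route at 19.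

**Step 15.** Two processes threaten it: hydrogenolysis of the C5–O1 bond, which in 20 is both benzylic and part of an enol ether, and palladium-induced migration of the double bond towards C4 before reduction, which would erase the C4 configuration. The fallback sets out from 20 and decouples the two events. The homogeneous catalyst [Ir(cod)(PCy3)(py)]PF6 under H2 in CH2Cl2 reduces tetrasubstituted alkenes without hydrogenolysis and should give (2R,3S,4R,5S)-5-[4-(benzyloxy)phenyl]-2-{4-(benzyloxy)-3-[(2R)-1-[4-(benzyloxy)phenyl]propan-2-yl]phenyl}-3,4-dimethyloxolane F2 by addition to the same open face. A brief hydrogenolysis of F2 over Pd/C in neutral EtOAc–MeOH, now on a saturated 2,5-diaryloxolane, comes back at 21.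

**Step 5.** Ring B carries an ortho benzyloxy group and is twisted out of the alkene plane. Turnover may therefore be slow, and catalyst-induced E/Z isomerisation or weaker face discrimination may lower the enantiomeric purity. The fallback sets out from 7 and replaces asymmetric catalysis by resolution. Hydrogenation with the achiral catalyst [Ir(cod)(PCy3)(py)]PF6 gives racemic 1-(benzyloxy)-2-{1-[4-(benzyloxy)phenyl]propan-2-yl}-4-bromobenzene F3, which is separated by preparative chromatography on a chiral stationary phase; the R enantiomer is 8. Half the material is lost, which is acceptable on an early, cheap fragment.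

**Step 10.** The aldehyde 15 can epimerise at the α-carbon in basic methanol, or lose silanolate by β-elimination to the conjugated enal, before the homologation reagent has reacted. The fallback sets out from 15 and avoids alkoxide base (Corey–Fuchs sequence). CBr4 and PPh3 in CH2Cl2 at 0 °C give tert-butyl{[(1S,2R)-1-[4-(benzyloxy)phenyl]-4,4-dibromo-2-methylbut-3-en-1-yl]oxy}dimethylsilane F4. Treating F4 with n-BuLi (2 equiv) in THF at −78 °C, then water, comes back at 16.

## Further compounds

F1 | step 13 | (4R,5S)-5-[4-(benzyloxy)phenyl]-2-{4-(benzyloxy)-3-[(2R)-1-[4-(benzyloxy)phenyl]propan-2-yl]phenyl}-4-methyl-4,5-dihydrofuran | C[C@@H]1C=C(c2ccc(OCc3ccccc3)c([C@H](C)Cc3ccc(OCc4ccccc4)cc3)c2)O[C@@H]1c1ccc(OCc2ccccc2)cc1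
F2 | step 15 | (2R,3S,4R,5S)-5-[4-(benzyloxy)phenyl]-2-{4-(benzyloxy)-3-[(2R)-1-[4-(benzyloxy)phenyl]propan-2-yl]phenyl}-3,4-dimethyloxolane | C[C@@H]1[C@H](C)[C@H](c2ccc(OCc3ccccc3)c([C@H](C)Cc3ccc(OCc4ccccc4)cc3)c2)O[C@@H]1c1ccc(OCc2ccccc2)cc1
F3 | step 5 | racemic 1-(benzyloxy)-2-{1-[4-(benzyloxy)phenyl]propan-2-yl}-4-bromobenzene | Brc1ccc(OCc2ccccc2)c(C(C)Cc2ccc(OCc3ccccc3)cc2)c1
F4 | step 10 | tert-butyl{[(1S,2R)-1-[4-(benzyloxy)phenyl]-4,4-dibromo-2-methylbut-3-en-1-yl]oxy}dimethylsilane | BrC(Br)=C[C@@H](C)[C@H](O[Si](C)(C)C(C)(C)C)c1ccc(OCc2ccccc2)cc1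
A1 | alternative 1 | (4R,5S)-5-[4-(benzyloxy)phenyl]-4-methyl-3-methylideneoxolan-2-one | C[C@@H]1C(=C)C(=O)O[C@@H]1c1ccc(OCc2ccccc2)cc1
A2 | alternative 1 | ethyl (2E)-2-[(4,4,5,5-tetramethyl-1,3,2-dioxaborolan-2-yl)methyl]but-2-enoate | C/C=C(\CB1OC(C)(C)C(C)(C)O1)C(=O)OCC
A3 | alternative 2 | 2-[(2R)-2-{2-(benzyloxy)-5-[(2R,3S,4R,5S)-5-[4-(benzyloxy)phenyl]-3,4-dimethyloxolan-2-yl]phenyl}-1-[4-(benzyloxy)phenyl]propan-2-yl]-4,4,5,5-tetramethyl-1,3,2-dioxaborolane | C[C@@H]1[C@H](C)[C@H](c2ccc(OCc3ccccc3)c([C@@](C)(B3OC(C)(C)C(C)(C)O3)Cc3ccc(OCc4ccccc4)cc3)c2)O[C@@H]1c1ccc(OCc2ccccc2)cc1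
A4 | alternative 2 | {2-(benzyloxy)-5-[(2R,3S,4R,5S)-5-[4-(benzyloxy)phenyl]-3,4-dimethyloxolan-2-yl]phenyl}lithium | C[C@@H]1[C@H](C)[C@H](c2ccc(OCc3ccccc3)c([Li])c2)O[C@@H]1c1ccc(OCc2ccccc2)cc1
A5 | alternative 2 | 4,4,5,5-tetramethyl-2-(prop-1-en-2-yl)-1,3,2-dioxaborolane | CC(=C)B1OC(C)(C)C(C)(C)O1
A6 | alternative 2 | 4-(benzyloxy)phenyl trifluoromethanesulfonate | O=S(=O)(Oc1ccc(OCc2ccccc2)cc1)C(F)(F)F
A7 | alternative 3 | methyl (2R,3S)-2-[4-(benzyloxy)phenyl]-5-bromo-2,3-dihydro-1-benzofuran-3-carboxylate | Brc1ccc2O[C@@H](c3ccc(OCc4ccccc4)cc3)[C@@H](C(=O)OC)c2c1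
A8 | alternative 3 | methyl 2-[2-{[4-(benzyloxy)phenyl]methoxy}-5-bromophenyl]-2-diazoacetate | COC(=O)C(=[N+]=[N-])c1cc(Br)ccc1OCc1ccc(OCc2ccccc2)cc1
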